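Assumption: the target has no stereocentres (it is achiral), so "single enantiomer" is taken to mean the single (2'E,6'E,10'E) geometric isomer shown in the SMILES.

## Retrosynthetic overview

1. Benzoate C–O bond: target ⇐ ω-hydroxyferulenol + benzoyl chloride, acylating the primary allylic OH selectively over the 4-OH enol.
2. Coumarin C3–C1' bond: ω-hydroxyferulenol ⇐ 4-hydroxycoumarin + (2E,6E,10E)-12-hydroxyfarnesyl acetate by Pd-catalysed (Tsuji–Trost) C-allylation, with the acetate as leaving group.
3. C12–O bond: 12-hydroxyfarnesyl acetate ⇐ (2E,6E)-farnesyl acetate by E-selective SeO2 allylic hydroxylation.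
4. Rings: none is formed. The coumarin bicycle comes intact from 4-hydroxycoumarin and the phenyl ring from benzoyl chloride.
5. All three alkene geometries come from E,E-farnesyl acetate (2E, 6E) and the SeO2 step (10E). No protecting groups are used, because the acetate serves first as the C1 protecting group and then as the leaving group.

## Route

**Step 1**
Reactants: 1, (2E,6E)-farnesyl acetate
Product: 2, (2E,6E,10E)-12-hydroxy-3,7,11-trimethyldodeca-2,6,10-trien-1-yl acetate
Conditions: SeO2 (0.3 equiv), t-BuOOH (3 equiv), salicylic acid (0.1 equiv), CH2Cl2, 0 °C → rt, 24–40 h; then NaBH4, MeOH, −10 °C, 15 min to return over-oxidised 12-al to the 12-ol; chromatography, recycle recovered 1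
Reagents that add atoms: selenium dioxide, O=[Se]=O (delivers the OH oxygen); tert-butyl hydroperoxide, CC(C)(C)OO (terminal oxidant)
Why: Riley/Sharpless allylic oxidation (ene reaction then [2,3]-sigmatropic shift) attacks the most electron-rich, least hindered terminal trisubstituted alkene and oxidises its E-methyl, giving the (10E)-allylic alcohol; the 2,3-alkene is deactivated by the allylic acetate.

**Step 2**
Reactants: 2, 12-hydroxyfarnesyl acetate; 3, 4-hydroxycoumarin (2 equiv)
Product: 4, ω-hydroxyferulenol, i.e. 4-hydroxy-3-[(2E,6E,10E)-12-hydroxy-3,7,11-trimethyldodeca-2,6,10-trien-1-yl]-2H-chromen-2-one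
Conditions: Pd(PPh3)4 (5 mol %), DBU (2 equiv), degassed THF, rt → 45 °C; dilute HCl work-up; excess 3 removed by NaHCO3 wash
Reagents that add atoms: 4-hydroxycoumarin (3), O=c1cc(O)c2ccccc2o1
Why: Tsuji–Trost allylic alkylation. Pd(0) ionises the allylic acetate, not the free allylic alcohol under basic conditions, and the soft enolate of 3 (pKa ≈ 4) attacks the unhindered CH2 terminus to give the linear C3-allyl product. O-allyl and 3,3-diallyl by-products can be re-ionised by Pd(0) and funnelled to the mono-C-allyl product. The 2'E geometry is retained because syn/anti exchange would need an unfavourable tertiary σ-allyl-Pd.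

**Step 3**
Reactants: 4, ω-hydroxyferulenol; 5, benzoyl chloride (2.2 equiv)
Product: 6, E-ω-benzoyloxyferulenol (target)
Conditions: BzCl, Et3N (3 equiv), DMAP (0.1 equiv), CH2Cl2, 0 °C → rt, 2 h (forms the 4-O,12'-O-dibenzoate in situ); then MeOH, K2CO3, 0 °C, 20–30 min in the same pot (monitored by TLC); 1 M HCl work-up
Reagents that add atoms: benzoyl chloride (5), O=C(Cl)c1ccccc1
Why: Nucleophilic acyl substitution (DMAP-catalysed esterification). The transient 4-O-benzoyl enol ester is a vinylogous mixed anhydride (leaving-group pKa ≈ 5) and is methanolysed far faster than the primary alkyl benzoate (leaving-group pKa ≈ 16), so only the ω-benzoate remains. No alkene is touched and no stereo-element is created.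

## Compound list

1 | (2E,6E)-farnesyl acetate | CC(C)=CCC/C(C)=C/CC/C(C)=C/COC(C)=O | starting material
2 | (2E,6E,10E)-12-hydroxy-3,7,11-trimethyldodeca-2,6,10-trien-1-yl acetate | CC(=O)OC/C=C(\C)CC/C=C(\C)CC/C=C(\C)CO | intermediate
3 | 4-hydroxycoumarin | O=c1cc(O)c2ccccc2o1 | starting material
4 | ω-hydroxyferulenol | C/C(=C\Cc1c(O)c2ccccc2oc1=O)CC/C=C(\C)CC/C=C(\C)CO | intermediate
5 | benzoyl chloride | O=C(Cl)c1ccccc1 | starting material
6 | E-ω-benzoyloxyferulenol | C/C(=C\CC/C(C)=C/Cc1c(O)c2ccccc2oc1=O)CC/C=C(\C)COC(=O)c1ccccc1 | target

## Summary

Total steps: 3 (step 3 is a one-pot acylation followed by selective enol-ester cleavage).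
Longest linear sequence: 3 steps (1 → 2 → 4 → 6).

Steps most likely to fail, with fallbacks:

1. **Step 2 (Pd C-allylation).** Risks are 2'E/Z erosion, branched attack, elimination to the triene, and bis-allylation. Fallback: abandon π-allyl chemistry for an SN2 route. Make (2E,6E,10E)-12-benzoyloxyfarnesyl bromide (farnesol TBS ether → SeO2 → BzCl → Ph3PBr2) and C-alkylate the sodium salt of 4-hydroxycoumarin in aqueous/protic medium. This also puts the benzoate in before coupling.

2. **Step 1 (SeO2 oxidation).** Risks are modest yield, over-oxidation and competing oxidation at the 6,7-alkene. Fallback: rebuild the chain terminus instead of C–H oxidation. Terminal bromohydrin/epoxide of 1 (NBS, aq. THF; K2CO3), HIO4 cleavage to the trisnor aldehyde, E-selective Wittig with Ph3P=C(CH3)CHO, then Luche reduction to 2.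

3. **Step 3 (chemoselective benzoylation).** Risks are incomplete discrimination between the enol ester and the alkyl benzoate in the cleavage, or amine/alkoxide attack on the coumarin. Fallback: biocatalytic transesterification of 4 with vinyl benzoate and immobilised Candida antarctica lipase B, which should acylate only the primary alcohol and leave the enol OH untouched.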